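The polyene is cut at C11=C12 and C11'=C12' into the C10 trienedial and two C15 phosphonium salts, and both ring units are traced back to one achiral cyclohexa-1,4-diene ester. A single [4+2] cycloaddition forms C1–C6 and C4–C5, delivering the gem-dimethyl carbon C1, the tetrasubstituted C5=C6 alkene, C7 and an isolated C2=C3 alkene for later oxidation. It exploits the fact that ring A (C2–OH) and ring B (C2'/C3' cis-diol) share one 2,6,6-trimethylcyclohexene skeleton with C2 and C2' oxygenated on opposite faces, so both enantiomers of one cis-diol are used. The precursor is merely the pair 4-methylpenta-1,3-diene and ethyl but-2-ynoate.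

Key step: step 1

Remark on numbering: ring intermediates carry the locants of the cyclohexene carboxylate (C1 bears the side chain). These map onto carotenoid locants as C1→C6, C2→C5, C3→C4, C4→C3, C5→C2, C6→C1.

Assumption: the lipase follows the usual size rule for secondary alcohols and acetylates the unhindered C4–OH of the (4R,5S)-diol. Should it prefer the mirror image, acetate and recovered diol simply exchange branches and step 4 moves to the ring B branch.

**Step 1**
Reactants: 1 4-methylpenta-1,3-diene; 2 ethyl but-2-ynoate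
Product: 3 ethyl 2,6,6-trimethylcyclohexa-1,4-diene-1-carboxylate
Conditions: EtAlCl2 (0.3 equiv), CH2Cl2, −20 → 25 °C, slow addition of 1 (3 equiv)
Reagents that add atoms: none
Why: A concerted, asynchronous, normal-electron-demand [4+2] cycloaddition (Lewis-acid-promoted Diels–Alder reaction): EtAlCl2 binds the ester carbonyl, lowers the ynoate LUMO and enlarges its coefficient at the methyl-bearing β-carbon, which bonds first to the unsubstituted CH2 terminus of the diene (largest HOMO coefficient, remote from the two donor methyls), after which the CMe2 terminus closes onto the ester-bearing carbon. The closest known reaction type is the thermal or Lewis-acid Diels–Alder addition of 1,1-dimethylbutadiene to acetylenic esters and aldehydes. The one six-membered ring is closed by intermolecular cycloaddition, both σ bonds (C1–C6 and C2–C3 of the ester, i.e. C6–C1 and C5–C4 in carotenoid numbering) arising in the same step, and the alkyne dienophile gives the 1,4-diene directly. No stereocentre is created, so regiochemistry is the only selectivity required. The needed orientation (CMe2 next to the ester carbon) is secured electronically by the matching frontier coefficients, which outweighs the steric cost of joining the two most substituted carbons. EtAlCl2 also scavenges stray protons and slow addition keeps the diene dilute, both of which restrain cationic diene polymerisation, while the product alkenes are too poor as dienophiles to react further.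

**Step 2**
Reactants: 3 ethyl 2,6,6-trimethylcyclohexa-1,4-diene-1-carboxylate
Product: 4 racemic ethyl cis-4,5-dihydroxy-2,6,6-trimethylcyclohex-1-ene-1-carboxylate
Conditions: OsO4 (2 mol %), NMO, acetone/H2O, 25 °C
Reagents that add atoms: osmium tetroxide O=[Os](=O)(=O)=O; N-methylmorpholine N-oxide C[N+]1([O-])CCOCC1; water O
Why: Upjohn syn-dihydroxylation adds both oxygens suprafacially to the electron-rich cis-disubstituted C4=C5 alkene only (the tetrasubstituted enoate alkene is deactivated and shielded), which fixes the cis relationship of the two carbinol centres, and the enantiotopic alkene faces give the racemate.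

**Step 3**
Reactants: 4 racemic ethyl cis-4,5-dihydroxy-2,6,6-trimethylcyclohex-1-ene-1-carboxylate
Product: 5 ethyl (4R,5S)-4-acetoxy-5-hydroxy-2,6,6-trimethylcyclohex-1-ene-1-carboxylate and 6 ethyl (4S,5R)-4,5-dihydroxy-2,6,6-trimethylcyclohex-1-ene-1-carboxylate (left unacylated; separated by chromatography)
Conditions: Burkholderia cepacia lipase (Amano PS, immobilised), vinyl acetate, MTBE, 30 °C, to about half conversion
Reagents that add atoms: vinyl acetate C=COC(C)=O
Why: Lipase-catalysed kinetic resolution by irreversible transesterification should acetylate only the unhindered C4–OH (C5–OH is neopentylic) and only in the (4R) enantiomer (large group on the C5 side, medium group the C3 methylene), so the absolute configuration of both ring series is fixed here by sorting and neither enantiomer is discarded.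

**Step 4**
Reactants: 5 ethyl (4R,5S)-4-acetoxy-5-hydroxy-2,6,6-trimethylcyclohex-1-ene-1-carboxylate
Product: 7 ethyl (4R,5S)-4,5-dihydroxy-2,6,6-trimethylcyclohex-1-ene-1-carboxylate
Conditions: K2CO3 (cat.), EtOH, 25 °C
Reagents that add atoms: none
Why: Base-catalysed transesterification (ethanolysis) removes the secondary acetate, while the hindered conjugated ring ester is untouched and ethanol excludes ester scrambling.

**Step 5**
Reactants: 7 ethyl (4R,5S)-4,5-dihydroxy-2,6,6-trimethylcyclohex-1-ene-1-carboxylate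
Product: 9 ethyl (4R,5S)-2,6,6-trimethyl-4,5-(sulfonyldioxy)cyclohex-1-ene-1-carboxylate (cyclic sulfate), via cyclic sulfite 8 (not isolated)
Conditions: SOCl2, Et3N, CH2Cl2, 0 °C; then RuCl3 (1 mol %), NaIO4, MeCN/H2O, 0 °C
Reagents that add atoms: thionyl chloride O=S(Cl)Cl; sodium periodate [Na+].[O-]I(=O)(=O)=O
Why: Cyclic sulfate formation through the cyclic sulfite (diol sulfinylation, then RuO4-catalysed oxidation at sulfur, which is much faster than attack on the electron-poor tetrasubstituted alkene) touches no C–O bond, so both centres are retained.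

**Step 6**
Reactants: 9 ethyl (4R,5S)-2,6,6-trimethyl-4,5-(sulfonyldioxy)cyclohex-1-ene-1-carboxylate
Product: 11 ethyl (5R)-5-hydroxy-2,6,6-trimethylcyclohex-1-ene-1-carboxylate, via sodium sulfate monoester 10 (not isolated)
Conditions: NaBH4, DMA, 0 → 25 °C; then H2SO4 (cat.), H2O, THF, 25 °C
Reagents that add atoms: none
Why: SN2 opening of the cyclic sulfate by hydride occurs at C4 because C5 is neopentylic (flanked by quaternary C6), and acid hydrolysis of the remaining sulfate monoester cleaves S–O with retention at C5, whose descriptor changes to R only through loss of the C4 oxygen; NaBH4 leaves the hindered enoate alone.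

**Step 7**
Reactants: 11 ethyl (5R)-5-hydroxy-2,6,6-trimethylcyclohex-1-ene-1-carboxylate
Product: 12 (1R)-3-(hydroxymethyl)-2,2,4-trimethylcyclohex-3-en-1-ol
Conditions: i-Bu2AlH (3.5 equiv), CH2Cl2, −78 → 0 °C; aq. potassium sodium tartrate
Reagents that add atoms: none
Why: Hydride reduction of the α,β-unsaturated ester by i-Bu2AlH proceeds by 1,2-addition to the allylic alcohol, the free hydroxyl merely consuming one equivalent of reagent.

**Step 8**
Reactants: 12 (1R)-3-(hydroxymethyl)-2,2,4-trimethylcyclohex-3-en-1-ol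
Product: 13 (5R)-5-hydroxy-2,6,6-trimethylcyclohex-1-ene-1-carbaldehyde
Conditions: MnO2 (activated, excess), CH2Cl2, 25 °C
Reagents that add atoms: none
Why: Chemoselective allylic oxidation with MnO2 converts only the primary allylic alcohol, the saturated secondary carbinol being inert.

**Step 9**
Reactants: 13 (5R)-5-hydroxy-2,6,6-trimethylcyclohex-1-ene-1-carbaldehyde; 14 ethyl (E)-4-(diethoxyphosphoryl)-3-methylbut-2-enoate
Product: 15 ethyl (2E,4E)-5-[(5R)-5-hydroxy-2,6,6-trimethylcyclohex-1-en-1-yl]-3-methylpenta-2,4-dienoate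
Conditions: 14 (2.5 equiv), LiN(SiMe3)2 (2.4 equiv), THF, −78 → 25 °C
Reagents that add atoms: none
Why: Horner–Wadsworth–Emmons olefination of the hindered enal with the vinylogous phosphonate anion forms the new disubstituted alkene E, the excess reagent carries the free hydroxyl as its lithium alkoxide, and the trisubstituted alkene equilibrates towards E through the delocalised anion (any Z isomer converges at the phosphonium stage).

**Step 10**
Reactants: 15 ethyl (2E,4E)-5-[(5R)-5-hydroxy-2,6,6-trimethylcyclohex-1-en-1-yl]-3-methylpenta-2,4-dienoate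
Product: 16 (2E,4E)-5-[(5R)-5-hydroxy-2,6,6-trimethylcyclohex-1-en-1-yl]-3-methylpenta-2,4-dien-1-ol
Conditions: i-Bu2AlH (3.5 equiv), CH2Cl2, −78 °C; aq. potassium sodium tartrate
Reagents that add atoms: none
Why: 1,2-Hydride reduction of the dienoate with i-Bu2AlH gives the dienol without touching the alkene geometry.

**Step 11**
Reactants: 16 (2E,4E)-5-[(5R)-5-hydroxy-2,6,6-trimethylcyclohex-1-en-1-yl]-3-methylpenta-2,4-dien-1-ol
Product: 17 {(2E,4E)-5-[(5R)-5-hydroxy-2,6,6-trimethylcyclohex-1-en-1-yl]-3-methylpenta-2,4-dien-1-yl}triphenylphosphonium bromide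
Conditions: PPh3·HBr (1.1 equiv), MeOH, 25 °C
Reagents that add atoms: triphenylphosphine hydrobromide Br.c1ccc(cc1)P(c1ccccc1)c1ccccc1
Why: Phosphonium salt formation from an allylic alcohol (SN1-type ionisation to the pentadienyl cation, capture by PPh3 at the unhindered primary terminus under thermodynamic control) gives the E,E salt, and the homoallylic ring hydroxyl does not ionise.

**Step 12**
Reactants: 6 ethyl (4S,5R)-4,5-dihydroxy-2,6,6-trimethylcyclohex-1-ene-1-carboxylate
Product: 18 ethyl (4S,5R)-4,5-(isopropylidenedioxy)-2,6,6-trimethylcyclohex-1-ene-1-carboxylate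
Conditions: 2,2-dimethoxypropane, PPTS (cat.), acetone, 25 °C
Reagents that add atoms: 2,2-dimethoxypropane COC(C)(C)OC
Why: Acid-catalysed transketalisation closes the cis-diol to the cis-fused dioxolane, masking both hydroxyls against hydride, oxidant and base without touching either centre.

**Step 13**
Reactants: 18 ethyl (4S,5R)-4,5-(isopropylidenedioxy)-2,6,6-trimethylcyclohex-1-ene-1-carboxylate
Product: 19 [(4S,5R)-4,5-(isopropylidenedioxy)-2,6,6-trimethylcyclohex-1-en-1-yl]methanol
Conditions: i-Bu2AlH (2.2 equiv), CH2Cl2, −78 → 0 °C; aq. potassium sodium tartrate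
Reagents that add atoms: none
Why: Hydride reduction of the conjugated ester by 1,2-addition gives the allylic alcohol, the acetonide being inert to i-Bu2AlH at low temperature.

**Step 14**
Reactants: 19 [(4S,5R)-4,5-(isopropylidenedioxy)-2,6,6-trimethylcyclohex-1-en-1-yl]methanol
Product: 20 (4S,5R)-4,5-(isopropylidenedioxy)-2,6,6-trimethylcyclohex-1-ene-1-carbaldehyde
Conditions: MnO2 (activated, excess), CH2Cl2, 25 °C
Reagents that add atoms: none
Why: Allylic oxidation with MnO2 stops at the conjugated aldehyde and, with the diol masked, no glycol cleavage can intervene.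

**Step 15**
Reactants: 20 (4S,5R)-4,5-(isopropylidenedioxy)-2,6,6-trimethylcyclohex-1-ene-1-carbaldehyde; 14 ethyl (E)-4-(diethoxyphosphoryl)-3-methylbut-2-enoate
Product: 21 ethyl (2E,4E)-5-[(4S,5R)-4,5-(isopropylidenedioxy)-2,6,6-trimethylcyclohex-1-en-1-yl]-3-methylpenta-2,4-dienoate
Conditions: 14 (1.5 equiv), LiN(SiMe3)2 (1.4 equiv), THF, −78 → 25 °C
Reagents that add atoms: none
Why: Horner–Wadsworth–Emmons olefination as in step 9 gives the E disubstituted alkene, with the trisubstituted alkene equilibrating towards E through the phosphonate anion.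

**Step 16**
Reactants: 21 ethyl (2E,4E)-5-[(4S,5R)-4,5-(isopropylidenedioxy)-2,6,6-trimethylcyclohex-1-en-1-yl]-3-methylpenta-2,4-dienoate
Product: 22 (2E,4E)-5-[(4S,5R)-4,5-(isopropylidenedioxy)-2,6,6-trimethylcyclohex-1-en-1-yl]-3-methylpenta-2,4-dien-1-ol
Conditions: i-Bu2AlH (2.2 equiv), CH2Cl2, −78 °C; aq. potassium sodium tartrate
Reagents that add atoms: none
Why: 1,2-Hydride reduction of the dienoate with i-Bu2AlH gives the dienol, as in step 10.

**Step 17**
Reactants: 22 (2E,4E)-5-[(4S,5R)-4,5-(isopropylidenedioxy)-2,6,6-trimethylcyclohex-1-en-1-yl]-3-methylpenta-2,4-dien-1-ol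
Product: 24 {(2E,4E)-5-[(4S,5R)-4,5-dihydroxy-2,6,6-trimethylcyclohex-1-en-1-yl]-3-methylpenta-2,4-dien-1-yl}triphenylphosphonium bromide, via acetonide phosphonium bromide 23 (not isolated)
Conditions: PPh3·HBr (1.1 equiv), MeOH, 25 °C; then 48% aq. HBr (cat.), 40 °C
Reagents that add atoms: triphenylphosphine hydrobromide Br.c1ccc(cc1)P(c1ccccc1)c1ccccc1
Why: Phosphonium salt formation from the allylic alcohol as in step 11, followed in the same pot by acid-catalysed acetal hydrolysis, which the acid-stable phosphonium salt tolerates and which breaks no C–O bond at the carbinol centres.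

**Step 18**
Reactants: 24 {(2E,4E)-5-[(4S,5R)-4,5-dihydroxy-2,6,6-trimethylcyclohex-1-en-1-yl]-3-methylpenta-2,4-dien-1-yl}triphenylphosphonium bromide; 25 (2E,4E,6E)-2,7-dimethylocta-2,4,6-trienedial
Product: 26 (2E,4E,6E,8E,10E,12E)-13-[(4S,5R)-4,5-dihydroxy-2,6,6-trimethylcyclohex-1-en-1-yl]-2,7,11-trimethyltrideca-2,4,6,8,10,12-hexaenal
Conditions: 25 (3 equiv), NaOMe (1.1 equiv, added slowly), MeOH/CH2Cl2, 0 → 25 °C; then EtOH, reflux, dark
Reagents that add atoms: none
Why: Wittig olefination with the semi-stabilised allylic ylide is held at the mono-adduct by the excess of dialdehyde and the lower electrophilicity of the extended C25 aldehyde, and Z isomers at the new alkene are isomerised thermally to E.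

**Step 19**
Reactants: 26 (2E,4E,6E,8E,10E,12E)-13-[(4S,5R)-4,5-dihydroxy-2,6,6-trimethylcyclohex-1-en-1-yl]-2,7,11-trimethyltrideca-2,4,6,8,10,12-hexaenal; 17 {(2E,4E)-5-[(5R)-5-hydroxy-2,6,6-trimethylcyclohex-1-en-1-yl]-3-methylpenta-2,4-dien-1-yl}triphenylphosphonium bromide
Product: 27 (all-E)-(2R,2'R,3'S)-β,β-carotene-2,2',3'-triol
Conditions: 17 (1.3 equiv), NaOMe, MeOH/CH2Cl2, 25 °C; then EtOH, reflux, dark, argon; crystallisation
Reagents that add atoms: none
Why: The second Wittig olefination forms C11=C12 and completes the C40 skeleton in the presence of the three free hydroxyls (inert to methoxide), and thermal Z→E isomerisation with crystallisation should furnish the all-E polyene with the three carbinol centres unchanged.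

**Compound list**
1 | 4-methylpenta-1,3-diene | CC(C)=CC=C | starting material
2 | ethyl but-2-ynoate | CC#CC(=O)OCC | starting material
3 | ethyl 2,6,6-trimethylcyclohexa-1,4-diene-1-carboxylate (achiral) | CCOC(=O)C1=C(C)CC=CC1(C)C | intermediate
4 | racemic ethyl cis-4,5-dihydroxy-2,6,6-trimethylcyclohex-1-ene-1-carboxylate (drawn as the (4S,5R) enantiomer; mirror image equally present) | CCOC(=O)C1=C(C)C[C@H](O)[C@H](O)C1(C)C | intermediate
5 | ethyl (4R,5S)-4-acetoxy-5-hydroxy-2,6,6-trimethylcyclohex-1-ene-1-carboxylate | CCOC(=O)C1=C(C)C[C@@H](OC(C)=O)[C@@H](O)C1(C)C | intermediate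
6 | ethyl (4S,5R)-4,5-dihydroxy-2,6,6-trimethylcyclohex-1-ene-1-carboxylate (ring B series) | CCOC(=O)C1=C(C)C[C@H](O)[C@H](O)C1(C)C | intermediate
7 | ethyl (4R,5S)-4,5-dihydroxy-2,6,6-trimethylcyclohex-1-ene-1-carboxylate (ring A series) | CCOC(=O)C1=C(C)C[C@@H](O)[C@@H](O)C1(C)C | intermediate
8 | ethyl (4R,5S)-2,6,6-trimethyl-4,5-(sulfinyldioxy)cyclohex-1-ene-1-carboxylate (cyclic sulfite, epimers at sulfur) | CCOC(=O)C1=C(C)C[C@@H](OS(=O)O2)[C@@H]2C1(C)C | intermediate
9 | ethyl (4R,5S)-2,6,6-trimethyl-4,5-(sulfonyldioxy)cyclohex-1-ene-1-carboxylate (cyclic sulfate) | CCOC(=O)C1=C(C)C[C@@H](OS(=O)(=O)O2)[C@@H]2C1(C)C | intermediate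
10 | sodium (1R)-3-(ethoxycarbonyl)-2,2,4-trimethylcyclohex-3-en-1-yl sulfate | CCOC(=O)C1=C(C)CC[C@@H](OS(=O)(=O)[O-])C1(C)C.[Na+] | intermediate
11 | ethyl (5R)-5-hydroxy-2,6,6-trimethylcyclohex-1-ene-1-carboxylate | CCOC(=O)C1=C(C)CC[C@@H](O)C1(C)C | intermediate
12 | (1R)-3-(hydroxymethyl)-2,2,4-trimethylcyclohex-3-en-1-ol | OCC1=C(C)CC[C@@H](O)C1(C)C | intermediate
13 | (5R)-5-hydroxy-2,6,6-trimethylcyclohex-1-ene-1-carbaldehyde | O=CC1=C(C)CC[C@@H](O)C1(C)C | intermediate
14 | ethyl (E)-4-(diethoxyphosphoryl)-3-methylbut-2-enoate (commercial, E-rich mixture) | CCOC(=O)/C=C(\C)CP(=O)(OCC)OCC | starting material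
15 | ethyl (2E,4E)-5-[(5R)-5-hydroxy-2,6,6-trimethylcyclohex-1-en-1-yl]-3-methylpenta-2,4-dienoate | CCOC(=O)/C=C(C)/C=C/C1=C(C)CC[C@@H](O)C1(C)C | intermediate
16 | (2E,4E)-5-[(5R)-5-hydroxy-2,6,6-trimethylcyclohex-1-en-1-yl]-3-methylpenta-2,4-dien-1-ol | OC/C=C(C)/C=C/C1=C(C)CC[C@@H](O)C1(C)C | intermediate
17 | {(2E,4E)-5-[(5R)-5-hydroxy-2,6,6-trimethylcyclohex-1-en-1-yl]-3-methylpenta-2,4-dien-1-yl}triphenylphosphonium bromide | c1ccccc1[P+](c1ccccc1)(c1ccccc1)C/C=C(C)/C=C/C1=C(C)CC[C@@H](O)C1(C)C.[Br-] | intermediate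
18 | ethyl (4S,5R)-4,5-(isopropylidenedioxy)-2,6,6-trimethylcyclohex-1-ene-1-carboxylate | CCOC(=O)C1=C(C)C[C@H](OC(C)(C)O2)[C@H]2C1(C)C | intermediate
19 | [(4S,5R)-4,5-(isopropylidenedioxy)-2,6,6-trimethylcyclohex-1-en-1-yl]methanol | OCC1=C(C)C[C@H](OC(C)(C)O2)[C@H]2C1(C)C | intermediate
20 | (4S,5R)-4,5-(isopropylidenedioxy)-2,6,6-trimethylcyclohex-1-ene-1-carbaldehyde | O=CC1=C(C)C[C@H](OC(C)(C)O2)[C@H]2C1(C)C | intermediate
21 | ethyl (2E,4E)-5-[(4S,5R)-4,5-(isopropylidenedioxy)-2,6,6-trimethylcyclohex-1-en-1-yl]-3-methylpenta-2,4-dienoate | CCOC(=O)/C=C(C)/C=C/C1=C(C)C[C@H](OC(C)(C)O2)[C@H]2C1(C)C | intermediate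
22 | (2E,4E)-5-[(4S,5R)-4,5-(isopropylidenedioxy)-2,6,6-trimethylcyclohex-1-en-1-yl]-3-methylpenta-2,4-dien-1-ol | OC/C=C(C)/C=C/C1=C(C)C[C@H](OC(C)(C)O2)[C@H]2C1(C)C | intermediate
23 | {(2E,4E)-5-[(4S,5R)-4,5-(isopropylidenedioxy)-2,6,6-trimethylcyclohex-1-en-1-yl]-3-methylpenta-2,4-dien-1-yl}triphenylphosphonium bromide | c1ccccc1[P+](c1ccccc1)(c1ccccc1)C/C=C(C)/C=C/C1=C(C)C[C@H](OC(C)(C)O2)[C@H]2C1(C)C.[Br-] | intermediate
24 | {(2E,4E)-5-[(4S,5R)-4,5-dihydroxy-2,6,6-trimethylcyclohex-1-en-1-yl]-3-methylpenta-2,4-dien-1-yl}triphenylphosphonium bromide | c1ccccc1[P+](c1ccccc1)(c1ccccc1)C/C=C(C)/C=C/C1=C(C)C[C@H](O)[C@H](O)C1(C)C.[Br-] | intermediate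
25 | (2E,4E,6E)-2,7-dimethylocta-2,4,6-trienedial | O=C/C(C)=C/C=C/C=C(C)/C=O | starting material
26 | (2E,4E,6E,8E,10E,12E)-13-[(4S,5R)-4,5-dihydroxy-2,6,6-trimethylcyclohex-1-en-1-yl]-2,7,11-trimethyltrideca-2,4,6,8,10,12-hexaenal | O=C/C(C)=C/C=C/C=C(C)/C=C/C=C(C)/C=C/C1=C(C)C[C@H](O)[C@H](O)C1(C)C | intermediate
27 | (all-E)-(2R,2'R,3'S)-β,β-carotene-2,2',3'-triol | CC1=C(/C=C/C(C)=C/C=C/C(C)=C/C=C/C=C(C)/C=C/C=C(C)/C=C/C2=C(C)C[C@H](O)[C@H](O)C2(C)C)C(C)(C)[C@H](O)CC1 | target

**Step count**
Total steps: 19. Longest linear sequence: 12 steps (steps 1–11, then step 19).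

**Steps most likely to fail**

Step 1 (cycloaddition). The Z-methyl keeps the s-cis conformer of the diene sparsely populated, so Lewis-acid-induced polymerisation of the diene may outrun the cycloaddition. The fallback sets out from compound 1 and comes back at compound 3. The more reactive dienophile but-2-ynal F1 is made from commercial but-2-yn-1-ol with MnO2 in CH2Cl2. It is heated with 1 (toluene, 80–110 °C, sealed vessel, BHT) and should give, with the same orientation, 2,6,6-trimethylcyclohexa-1,4-diene-1-carbaldehyde F2. Pinnick oxidation (NaClO2, NaH2PO4, 2-methylbut-2-ene, t-BuOH/H2O) then gives 2,6,6-trimethylcyclohexa-1,4-diene-1-carboxylic acid F3, and O-alkylation of its carboxylate (EtI, K2CO3, DMF) gives 3.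

Step 6 (hydride opening of the cyclic sulfate). The hydride may act as a base and cause E2 loss of sulfate across C3–C4 towards the conjugated dienoate. It may also transfer sluggishly, because the axial trajectory at C4 passes an axial C6 methyl. The fallback sets out from compound 9 and comes back at compound 11. The cyclic sulfate is opened with non-basic bromide (LiBr, THF, 25 °C) to lithium (1S,6S)-6-bromo-3-(ethoxycarbonyl)-2,2,4-trimethylcyclohex-3-en-1-yl sulfate F4. Hydrolysis (cat. H2SO4, H2O, THF) gives ethyl (4S,5S)-4-bromo-5-hydroxy-2,6,6-trimethylcyclohex-1-ene-1-carboxylate F5. Radical debromination (Bu3SnH, AIBN, toluene, 80 °C) removes the halogen without touching C5 and gives 11.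

Step 3 (enzymatic sorting). The enzyme may discriminate the two enantiomers too weakly, or acylate too slowly beside the neopentylic carbinol, so that both streams stay enantiomerically impure. The fallback sets out from compound 4 and comes back at compounds 6 and 7, and step 4 then drops out. The C4–OH of racemic 4 is esterified with (S)-2-methoxy-2-phenylacetic acid (DCC, DMAP cat., CH2Cl2, 0 °C). This gives the diastereomers ethyl (4S,5R)-5-hydroxy-4-{[(2S)-2-methoxy-2-phenylacetyl]oxy}-2,6,6-trimethylcyclohex-1-ene-1-carboxylate F6 and ethyl (4R,5S)-5-hydroxy-4-{[(2S)-2-methoxy-2-phenylacetyl]oxy}-2,6,6-trimethylcyclohex-1-ene-1-carboxylate F7. They are separated by chromatography or crystallisation. Ethanolysis (K2CO3, EtOH) releases 6 from F6 and 7 from F7.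

**Further compounds**
F1 | step 1 | but-2-ynal | CC#CC=O
F2 | step 1 | 2,6,6-trimethylcyclohexa-1,4-diene-1-carbaldehyde | O=CC1=C(C)CC=CC1(C)C
F3 | step 1 | 2,6,6-trimethylcyclohexa-1,4-diene-1-carboxylic acid | OC(=O)C1=C(C)CC=CC1(C)C
F4 | step 6 | lithium (1S,6S)-6-bromo-3-(ethoxycarbonyl)-2,2,4-trimethylcyclohex-3-en-1-yl sulfate | CCOC(=O)C1=C(C)C[C@H](Br)[C@@H](OS(=O)(=O)[O-])C1(C)C.[Li+]
F5 | step 6 | ethyl (4S,5S)-4-bromo-5-hydroxy-2,6,6-trimethylcyclohex-1-ene-1-carboxylate | CCOC(=O)C1=C(C)C[C@H](Br)[C@@H](O)C1(C)C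
F6 | step 3 | ethyl (4S,5R)-5-hydroxy-4-{[(2S)-2-methoxy-2-phenylacetyl]oxy}-2,6,6-trimethylcyclohex-1-ene-1-carboxylate | CCOC(=O)C1=C(C)C[C@H](OC(=O)[C@@H](OC)c2ccccc2)[C@H](O)C1(C)C
F7 | step 3 | ethyl (4R,5S)-5-hydroxy-4-{[(2S)-2-methoxy-2-phenylacetyl]oxy}-2,6,6-trimethylcyclohex-1-ene-1-carboxylate | CCOC(=O)C1=C(C)C[C@@H](OC(=O)[C@@H](OC)c2ccccc2)[C@@H](O)C1(C)C
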